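**Retrosynthetic overview**
- Surinone B is traced back, by hydrogenation of a C2'=C3' alkene and a retro-oxa-Michael ring opening, to a 2-(10-phenyldecyl)dihydropyranone.
- The route rests on one feature: the enol oxygen on ring C3 can be tied to chain carbon C3' through ring C2, C1' and C2' as a six-membered 4-pyranone fused to the cyclohexanone. In that pyranone, C3' is the O–CH= β-carbon of an enone and can accept a radical.
- The C3'–C4' bond is therefore cut to the bicyclic pyranone and a 10-phenyldecyl radical, released by reductive decarboxylation of the N-acyloxyphthalimide of 11-phenylundecanoic acid.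
- The pyranone comes from 2-acetylcyclohexane-1,3-dione and DMF dimethyl acetal; the acid comes from phenylmagnesium bromide and 11-bromoundecanoic acid.
- Ring order: the carbocycle is bought, the pyranone ring is closed in step 1, serves as the acceptor in step 4 and is opened again in step 5.

Key step: step 4

Remark: the target is drawn as one enol tautomer of an achiral 2-acylcyclohexane-1,3-dione; tautomers are treated as one compound, and no stereocentre has to be set. Primes denote acyl-chain carbons (C1' is the enol carbon).

**Step 1**
Reactants: 1 2-acetylcyclohexane-1,3-dione; 2 N,N-dimethylformamide dimethyl acetal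
Product: 4 7,8-dihydro-4H-chromene-4,5(6H)-dione, via dimethylaminoacryloyl triketone 3 (not isolated)
Conditions: PhMe, 80 °C; evaporate; then AcOH, 100 °C
Reagents that add atoms: none
Why: Amide-acetal condensation at the acetyl methyl group gives the vinylogous amide, and in hot acetic acid the acidic ring enol oxygen adds to its β-carbon with loss of dimethylamine (enaminone-to-pyranone cyclisation, as in the chromone synthesis from o-hydroxyaryl enaminones), the acid keeping the liberated amine from re-opening the ring.

**Step 2**
Reactants: 5 11-bromoundecanoic acid; 6 phenylmagnesium bromide (2.5 equiv)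
Product: 8 11-phenylundecanoic acid, via bromomagnesium 11-bromoundecanoate 7 (not isolated)
Conditions: Li2CuCl4 (3 mol %), THF, −20 °C to rt; then 1 M HCl
Reagents that add atoms: none
Why: The first equivalent of the Grignard reagent converts the acid into its unreactive bromomagnesium carboxylate, after which the copper-catalysed Kochi-type coupling of the aryl Grignard reagent with the primary bromide forms the aryl–alkyl bond.

**Step 3**
Reactants: 8 11-phenylundecanoic acid
Product: 9 1,3-dioxoisoindolin-2-yl 11-phenylundecanoate
Conditions: N-hydroxyphthalimide, DIC, DMAP (cat.), CH2Cl2, rt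
Reagents that add atoms: N-hydroxyphthalimide, ON1C(=O)c2ccccc2C1=O
Why: Carbodiimide (Steglich-type) esterification of an unhindered primary acid with the N-hydroxy imide should give the redox-active ester cleanly.

**Step 4**
Reactants: 4 7,8-dihydro-4H-chromene-4,5(6H)-dione; 9 1,3-dioxoisoindolin-2-yl 11-phenylundecanoate (1.5 equiv)
Product: 10 racemic 2-(10-phenyldecyl)-2,3,7,8-tetrahydro-4H-chromene-4,5(6H)-dione
Conditions: undivided cell, reticulated vitreous carbon cathode, Zn anode, nBu4NBF4 (0.1 M), AcOH (3 equiv), DMF, constant current 5 mA, about 2.5 F/mol of 4, rt, N2
Reagents that add atoms: none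
Why: Electron transfer from the carbon cathode to ester 9 gives a radical anion that fragments to phthalimide anion, CO2 and the primary 10-phenyldecyl radical, which adds to C2 of pyranone 4 (the O–CH= carbon, C3' of the target) to form the C3'–C4' bond; the resulting α-keto radical at C3 is reduced to the enolate and protonated by acetic acid, the zinc anode being the electron source. The reaction is a decarboxylative Giese addition of a redox-active ester, a type established for chromones and other enones under cathodic or photoredox reduction and applied here to a new bicyclic pyranone. No ring is closed. The single new stereocentre, C2 of 10, is formed without control as a racemate, which is acceptable because step 5 removes it. The step needs attack at C2 and not at the ring-fusion carbon C8a, and reduction of the ester before the pyranone; C2 is the only unsubstituted β-carbon of an enone made more electron-poor by the C5 ketone, while the ester is expected to be reduced at a less negative potential and is kept in excess. Pyranone 4 carries no acidic hydrogen or free enolate that could quench the radical, and acetic acid should protonate the adduct enolate before it can expel the ring oxygen.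

**Step 5**
Reactants: 10 racemic 2-(10-phenyldecyl)-2,3,7,8-tetrahydro-4H-chromene-4,5(6H)-dione
Product: 12 surinone B (2-(1-hydroxy-13-phenyltridecylidene)cyclohexane-1,3-dione), via enoyl triketone 11 (not isolated)
Conditions: DBU (1.5 equiv), THF, 40 °C; then 10% Pd/C, H2 (1 atm), rt; then 1 M HCl work-up
Reagents that add atoms: none
Why: DBU removes a C3 proton and the enolate expels the ring oxygen as the stabilised triketonate (E1cB retro-oxa-Michael opening, pulled forward by salt formation of the acidic triketone), and catalytic hydrogenation of the salt then saturates only the disubstituted C2'=C3' alkene, since the chelated tetrasubstituted enol, the ketones and the phenyl ring are inert to Pd/C at 1 atm.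

**Compound list**
1 | 2-acetylcyclohexane-1,3-dione | CC(=O)C1C(=O)CCCC1=O | starting material
2 | N,N-dimethylformamide dimethyl acetal | COC(OC)N(C)C | starting material
3 | 2-[(2E)-3-(dimethylamino)prop-2-enoyl]cyclohexane-1,3-dione, drawn as its enol | CN(C)/C=C/C(O)=C1C(=O)CCCC1=O | intermediate (not isolated)
4 | 7,8-dihydro-4H-chromene-4,5(6H)-dione | O=C1C=COC2=C1C(=O)CCC2 | intermediate
5 | 11-bromoundecanoic acid | OC(=O)CCCCCCCCCCBr | starting material
6 | phenylmagnesium bromide | Br[Mg]c1ccccc1 | starting material
7 | bromomagnesium 11-bromoundecanoate | BrCCCCCCCCCCC(=O)O[Mg]Br | intermediate (not isolated)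
8 | 11-phenylundecanoic acid | OC(=O)CCCCCCCCCCc1ccccc1 | intermediate
9 | 1,3-dioxoisoindolin-2-yl 11-phenylundecanoate | O=C(CCCCCCCCCCc1ccccc1)ON1C(=O)c2ccccc2C1=O | intermediate
10 | racemic 2-(10-phenyldecyl)-2,3,7,8-tetrahydro-4H-chromene-4,5(6H)-dione | O=C1CC(CCCCCCCCCCc2ccccc2)OC2=C1C(=O)CCC2 | intermediate
11 | 2-[(2E)-1-hydroxy-13-phenyltridec-2-en-1-ylidene]cyclohexane-1,3-dione (enol of the 2-enoyl triketone, present as its DBU salt) | O=C1CCCC(=O)C1=C(O)/C=C/CCCCCCCCCCc1ccccc1 | intermediate (not isolated)
12 | surinone B, 2-(1-hydroxy-13-phenyltridecylidene)cyclohexane-1,3-dione | O=C1CCCC(=O)C1=C(O)CCCCCCCCCCCCc1ccccc1 | target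

**Step count**
Total: 5 steps. Longest linear sequence: 4 steps (steps 2, 3, 4, 5 from 11-bromoundecanoic acid).

**Steps most likely to fail**

1. Step 4. The pyranone, especially when chelated by zinc ions, may be reduced at the cathode in competition with the ester and then dimerise. The alkyl radical may dimerise or abstract hydrogen faster than it adds. The adduct enolate may also open in the cell and react further.
Fallback: a polar copper-mediated conjugate addition in place of the radical addition, setting out from 6 and 4 and returning at 10. Phenylmagnesium bromide 6 would be coupled with an excess of 1,10-dibromodecane (Li2CuCl4, THF) to give (10-bromodecyl)benzene F1. Magnesium insertion in THF would give (10-phenyldecyl)magnesium bromide F2. With CuBr·SMe2 and Me3SiCl in THF at −78 °C, F2 should deliver the alkyl group to C2 of pyranone 4, as organocopper reagents do with chromones, giving the silyl dienol ether 2-(10-phenyldecyl)-4-(trimethylsilyloxy)-7,8-dihydro-2H-chromen-5(6H)-one F3. Dilute acid would hydrolyse F3 to 10.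

2. Step 5. The retro-oxa-Michael opening may stall or reverse, the ring closing again before the alkene is reduced, or a nucleophile may add to the liberated enone.
Fallback: build the enoyl triketone by aldol condensation, without any ring opening, setting out from 8 and 1 and returning at 11. Acid 8 would be reduced with LiAlH4 in THF to 11-phenylundecan-1-ol F4. Dess–Martin oxidation would give 11-phenylundecanal F5. Slow addition of F5 to 1 with catalytic pyrrolidine and 4 Å molecular sieves in CH2Cl2 should condense it at the acetyl methyl group to give 11 as its ammonium salt. This salt would be hydrogenated over Pd/C as in the second half of step 5 to give 12.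

3. Step 2. Aryl transfer to the sparingly soluble carboxylate salt may be slow, so that biphenyl formation and reduction or elimination of the bromide take over.
Fallback: a Negishi coupling with reversed polarity, setting out from 5 and returning at 8. Fischer esterification of 5 (MeOH, H2SO4) would give methyl 11-bromoundecanoate F6. Zinc insertion (Zn dust, LiCl, THF, 50 °C) would give (11-methoxy-11-oxoundecyl)zinc bromide F7. Coupling of F7 with iodobenzene (Pd(OAc)2, SPhos, THF) would give methyl 11-phenylundecanoate F8. Saponification with LiOH in aqueous THF and acidification would give 8.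

**Further compounds**
F1 | step 4 | (10-bromodecyl)benzene | BrCCCCCCCCCCc1ccccc1
F2 | step 4 | (10-phenyldecyl)magnesium bromide | Br[Mg]CCCCCCCCCCc1ccccc1
F3 | step 4 | racemic 2-(10-phenyldecyl)-4-(trimethylsilyloxy)-7,8-dihydro-2H-chromen-5(6H)-one | C[Si](C)(C)OC1=CC(CCCCCCCCCCc2ccccc2)OC2=C1C(=O)CCC2
F4 | step 5 | 11-phenylundecan-1-ol | OCCCCCCCCCCCc1ccccc1
F5 | step 5 | 11-phenylundecanal | O=CCCCCCCCCCCc1ccccc1
F6 | step 2 | methyl 11-bromoundecanoate | COC(=O)CCCCCCCCCCBr
F7 | step 2 | (11-methoxy-11-oxoundecyl)zinc bromide | COC(=O)CCCCCCCCCC[Zn]Br
F8 | step 2 | methyl 11-phenylundecanoate | COC(=O)CCCCCCCCCCc1ccccc1
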